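Compound numbers are those of the steps and the compound list below. "Prenyl" means 3-methylbut-2-en-1-yl. Benzofuran numbering: O1, C2, C3, C3a, C4 to C7, C7a; ring A is the benzo ring, ring B the aryl group on C2.

## Analysis of the target

The target 18 is a 2-arylbenzofuran whose furan ring (O1, C2, C3, C3a, C7a) is fused to a fully loaded ring A: hydroxyl on C4, prenyl on C5, methoxy on C6 and hydrogen only on C7. C2 carries a 2,4-dihydroxyphenyl ring B and C3 a formyl group. There is no stereocentre, and the only non-aromatic alkene is the prenyl double bond, which has no geometric isomers, so the problem is one of regiochemistry and functional-group tolerance. The prenyl group lies ortho to the free 4-OH and closes to a 2,2-dimethylchroman in protic acid, the aldehyde can form a lactol with the 2'-OH, and three phenols on two electron-rich rings are easily oxidised. The difficulty is threefold: four contiguous substituents from C3a to C6, two ring A oxygens that must end differentiated (4-OH against 6-OMe), and a formyl group that must go to C3 although C7, flanked by O1 and the 6-methoxy group, is at least as reactive toward electrophilic formylation. The strategy rests on the C2=C3 bond: C2 bears O1 and ring B and so sits at the oxidation level of an aryl ester carbonyl, while C3 is a benzylic carbon on C3a that bears the formyl carbon. Read as an olefin, this bond is a carbonyl-olefination retron inside the furan: C2 and ring B come from an aroyl ester on the ring A phenol oxygen, and C3 from a phosphonium-bearing benzylic carbon that already carries the formyl carbon as an acetal. With the 4-oxygen written as a methyl ether, the ring A building block 6 is symmetric, so the carbon that becomes C3 can enter ortho to the future O1 in only one way.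

## Retrosynthetic reasoning

18 to 17: the last bond cut is the O–CH3 bond at C4. It is placed at the very end because the free 4-OH next to the prenyl group must not meet protic acid. It is made selective by the formyl oxygen, which can bind a Lewis acid together with the peri 4-methoxy oxygen, whereas the 6-methoxy oxygen has no such partner. The forward step therefore has to be aprotic, neutral and chelation-driven.

17 to 16: the two methoxymethyl ethers of ring B and the dimethyl acetal on C3 are returned together. One acid treatment removes all three, and it is run while both oxygens flanking the prenyl group are still methyl ethers, so that no chroman can form.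

16 to 14 by way of ylide 15: the C2=C3 bond is cut into the aryl ester carbonyl and the phosphonium-substituted benzylic carbon of 14. This cut is preferred to an O1–C2 or C3–C3a disconnection because it closes the ring and places the formyl carbon on C3 in one operation, without any electrophilic substitution on a nucleus where C7 would compete. The forward reaction needs an ylide that olefinates the neighbouring ester instead of being acylated or losing methoxide.

14 to 10 and 13: the ester C–O bond is cut, which separates ring B as the protected acid 13 from the ring A phosphonium phenol 10. A carbodiimide coupling is planned instead of an acid chloride, because an aroyl chloride with an ortho methoxymethoxy group cyclises onto itself. Acid 13 goes back through its methoxymethyl ester 12 to 2,4-dihydroxybenzoic acid 11.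

10 to 9: the C–P bond is cut to the benzylic alcohol 9. Forward, the hydroxyl leaves with help from the ortho hydroxyl and the ortho and para methoxy groups, and the phosphine captures the resulting quinone methide. The task is to achieve this with acid weak enough to leave the acetal and the prenyl alkene alone.

9 to 6 and 7: the C3a–C3 bond is cut into the symmetric phenol 6 and the aldehyde 7, which supplies C3 and the masked formyl carbon. The magnesium phenoxide 8 delivers the aldehyde to the ortho carbon; both ortho positions of 6 are equivalent and the para position is occupied, so one constitution results.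

6 to 5, then to 2 and 3 by way of aryllithium 4, then to 1: the aryl–prenyl bond is cut at the carbon between the two methoxy groups. A phenoxide would be prenylated ortho to its oxygen, so the phenol 1 is masked as the bulky silyl ether 2. The two methoxy groups then direct lithiation between them to give 4, which is allylated with 3. Desilylation of 5 returns phenol 6.

## Alternatives that were turned down

Alternative 1: The formyl carbon is traced back to a CH2 bridge between C3 and the 2'-oxygen, giving the pterocarpene 7,9-dimethoxy-8-prenyl-6H-benzofuro[3,2-c]chromen-3-yl pivalate A1. The C3–CH2 bond of A1 is then cut to the 3-unsubstituted benzofuran 4-(4,6-dimethoxy-5-prenylbenzofuran-2-yl)-3-hydroxyphenyl pivalate A2.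
- Forward key step: acid condenses a one-carbon aldehyde with the 2'-OH of A2, and the oxocarbenium ion attacks C3 in an oxa-Pictet–Spengler closure of the pyran ring to give A1. Later the O–CH2 bridge has to be oxidised to the lactol level and opened to the aldehyde.
- For: the tether sends the carbon to C3 and not to C7. A2 can be made by the best-precedented form of the ester Wittig closure, with an unsubstituted ylide, and on that point this plan is stronger than the chosen one.
- Against: A2 needs the two ring B oxygens differentiated, which costs extra steps. The acid and the carbon electrophile meet the prenyl alkene and the free C7. The oxidation of A1 must stop at the aldehyde level instead of running on to the coumestan lactone, and must spare the prenyl CH2, which is both benzylic and allylic. The 4-O-demethylation is still needed afterwards.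
- Comparison: the chosen route carries the formyl carbon at its final oxidation level from the hydroxyalkylation onward and needs no oxidation in the presence of the prenyl group. It accepts a more crowded ylide in return.

Alternative 2: Ring A is cut away completely. The four bonds C7–C7a, C6–C7, C4–C5 and C3a–C4 go back to the furyl diazo ketone 2-diazo-1-{5-[2,4-bis(methoxymethoxy)phenyl]-4-(1,3-dioxolan-2-yl)furan-2-yl}ethanone A4 and the ynol ether 1-methoxy-5-methylhex-4-en-1-yne A5.
- Forward key step: a Danheiser benzannulation. Photolysis of A4 triggers the Wolff shift to a furyl ketene, which adds to A5 in a [2+2] reaction. 4π opening and 6π closure onto the furan then give 2-[2,4-bis(methoxymethoxy)phenyl]-3-(1,3-dioxolan-2-yl)-6-methoxy-5-prenylbenzofuran-4-ol A3.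
- For: the regiochemistry of ring A is written into the alkyne, and the 4-hydroxyl of A3 is born free while the 6-oxygen is already methylated. No late selective demethylation is needed, and here this plan is stronger than the chosen one.
- Against: A4 is a trisubstituted furan that needs a synthesis of its own, and A5 is a sensitive skipped enyne. The ketene can also be intercepted by the prenyl alkene. A3 has the free 4-hydroxyl beside the prenyl group before the acetal and the methoxymethyl ethers are removed, so the unavoidable acid step invites chroman formation.
- Comparison: the chosen route is shorter, uses only thermal ionic chemistry from a symmetric phenol, and runs its acid step before the 4-hydroxyl is set free. It pays with one chelation-controlled demethylation.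

Alternative 3: The furan O1–C2 bond and the formyl group are traced back to a pyranone. The precursor is the isoflavone 7-hydroxy-3-(2-hydroxy-4,6-dimethoxy-5-prenylphenyl)chromen-4-one A7.
- Forward key step: strong acid in a fluorinated alcohol with a trace of water opens the pyranone of A7 at its ring O–CH bond. The phenol of the 3-aryl group then closes on the former ketone carbon and gives 2-(2,4-dihydroxyphenyl)-4,6-dimethoxy-5-prenylbenzofuran-3-carbaldehyde A6. The constitution of A6 is that of 17.
- For: the key step needs no protecting group on ring B and sets the formyl group on C3 by construction. In protecting-group economy it is stronger than the chosen plan.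
- Against: a strong acid in a cation-stabilising solvent is the worst environment for the prenyl alkene (hydration, cation–arene cyclisation). A7 needs a 3-aryl group with two ortho oxygens and a prenyl group, which is awkward to attach to a chromone. The ring-opened dicarbonyl intermediate can also close back to A7 instead of going on to A6. The 4-O-demethylation is still required.
- Comparison: the chosen route reaches 17, the same compound as A6, by a ring closure under a weak amine base and then dilute aqueous acid, which the prenyl group tolerates better. The price is two steps spent on the ring B protecting groups.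

Key step: step 9

Assumption: commercial aqueous 2,2-dimethoxyacetaldehyde is extracted into CH2Cl2 and dried (MgSO4, then 4 Å sieves) before step 4. Compounds 9, 10 and 14 are racemic; their single stereocentre becomes the sp2 carbon C3 in step 9.

## Steps

Step 1
Reactants: 1 3,5-dimethoxyphenol
Product: 2 (3,5-dimethoxyphenoxy)triisopropylsilane
Conditions: TIPSCl, imidazole, DMF, rt
Reagents that add atoms: chlorotriisopropylsilane, CC(C)[Si](Cl)(C(C)C)C(C)C
Why: Standard O-silylation of a phenol; the bulky, weakly coordinating silyl ether survives the alkyllithium and keeps metalation away from its own ortho positions.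

Step 2
Reactants: 2 (3,5-dimethoxyphenoxy)triisopropylsilane; 3 prenyl bromide (1-bromo-3-methylbut-2-ene)
Product: 5 triisopropyl[3,5-dimethoxy-4-(3-methylbut-2-en-1-yl)phenoxy]silane, via aryllithium 4 (not isolated)
Conditions: n-BuLi, THF, 0 °C to rt; CuBr·SMe2 (10 mol%), then 3, −78 °C to 0 °C
Reagents that add atoms: n-butyllithium, [Li]CCCC (supplies lithium to intermediate 4 only)
Why: Directed ortho metalation should occur at the carbon flanked by both methoxy groups, since the silyloxy group is a poor director and shields its neighbours; copper-catalysed allylation of the aryllithium should then take place at the unsubstituted CH2 terminus of 3 (SN2) and not at the gem-dimethyl end.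

Step 3
Reactants: 5 triisopropyl[3,5-dimethoxy-4-(3-methylbut-2-en-1-yl)phenoxy]silane
Product: 6 3,5-dimethoxy-4-(3-methylbut-2-en-1-yl)phenol
Conditions: TBAF, THF, 0 °C; aq. NH4Cl
Reagents that add atoms: none
Why: Fluoride-induced cleavage of the aryl silyl ether, which touches neither the methyl ethers nor the alkene.

Step 4
Reactants: 6 3,5-dimethoxy-4-(3-methylbut-2-en-1-yl)phenol; 7 2,2-dimethoxyacetaldehyde
Product: 9 racemic 2-(1-hydroxy-2,2-dimethoxyethyl)-3,5-dimethoxy-4-(3-methylbut-2-en-1-yl)phenol, via bromomagnesium phenoxide 8 (not isolated)
Conditions: EtMgBr (1.0 equiv), Et2O, 0 °C; solvent exchange to CH2Cl2; anhydrous 7 (1.2 equiv), rt; pH 7 phosphate buffer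
Reagents that add atoms: ethylmagnesium bromide, CC[Mg]Br (supplies MgBr to intermediate 8 only)
Why: Ortho-specific hydroxyalkylation of a magnesium phenoxide, in which magnesium binds the aldehyde and delivers it through a six-membered transition state to the ortho carbon; the two ortho positions of 6 are equivalent and the para position is blocked, and the product stays as a magnesium chelate until the neutral work-up, so a second addition or ionisation is not expected. The new stereocentre forms as a racemate and is removed in step 9.

Step 5
Reactants: 9 racemic 2-(1-hydroxy-2,2-dimethoxyethyl)-3,5-dimethoxy-4-(3-methylbut-2-en-1-yl)phenol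
Product: 10 racemic {1-[2-hydroxy-4,6-dimethoxy-5-(3-methylbut-2-en-1-yl)phenyl]-2,2-dimethoxyethyl}triphenylphosphonium bromide
Conditions: PPh3·HBr (1.05 equiv), 4 Å MS, MeCN, rt
Reagents that add atoms: triphenylphosphine hydrobromide, Br.c1ccc(cc1)P(c1ccccc1)c1ccccc1
Why: Known conversion of o-hydroxybenzylic alcohols into phosphonium salts by protonation, loss of water to the o-quinone methide (benzylic cation) and capture by the phosphine; the cation is stabilised by one hydroxyl and two methoxy groups in ortho and para positions, so room temperature and the weak acid Ph3PH+ should suffice, which spares the acetal and the alkene.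

Step 6
Reactants: 11 2,4-dihydroxybenzoic acid
Product: 12 methoxymethyl 2,4-bis(methoxymethoxy)benzoate
Conditions: NaH (3.5 equiv), MOMCl (3.5 equiv), DMF, 0 °C to rt
Reagents that add atoms: chloromethyl methyl ether, COCCl
Why: Exhaustive O-alkylation of the carboxylate and both phenoxides (Williamson type); NaH is used because the 2-hydroxyl is hydrogen-bonded to the carbonyl group and is alkylated only as its anion.

Step 7
Reactants: 12 methoxymethyl 2,4-bis(methoxymethoxy)benzoate
Product: 13 2,4-bis(methoxymethoxy)benzoic acid
Conditions: NaOH, THF/H2O, rt; then 1 M HCl to pH 4, 0 °C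
Reagents that add atoms: sodium hydroxide, [Na+].[OH-]
Why: Saponification of the acyloxymethyl ester; aryl methoxymethyl ethers are inert to hydroxide and survive the brief, cold, mildly acidic work-up.

Step 8
Reactants: 10 racemic {1-[2-hydroxy-4,6-dimethoxy-5-(3-methylbut-2-en-1-yl)phenyl]-2,2-dimethoxyethyl}triphenylphosphonium bromide; 13 2,4-bis(methoxymethoxy)benzoic acid
Product: 14 racemic {1-[2-{[2,4-bis(methoxymethoxy)benzoyl]oxy}-4,6-dimethoxy-5-(3-methylbut-2-en-1-yl)phenyl]-2,2-dimethoxyethyl}triphenylphosphonium bromide
Conditions: DCC, DMAP (10 mol%), CH2Cl2, 0 °C to rt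
Reagents that add atoms: none
Why: Steglich esterification of the phenol; carbodiimide activation avoids the acid chloride of 13 (an ortho methoxymethoxy aroyl chloride cyclises to a benzodioxinone) and keeps bromide as the only counter-ion, and the catalytic amount of DMAP should not start ylide chemistry at room temperature.

Step 9
Reactants: 14 racemic {1-[2-{[2,4-bis(methoxymethoxy)benzoyl]oxy}-4,6-dimethoxy-5-(3-methylbut-2-en-1-yl)phenyl]-2,2-dimethoxyethyl}triphenylphosphonium bromide
Product: 16 2-[2,4-bis(methoxymethoxy)phenyl]-3-(dimethoxymethyl)-4,6-dimethoxy-5-(3-methylbut-2-en-1-yl)benzofuran, via phosphonium ylide 15 (not isolated)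
Conditions: Et3N (3 equiv), toluene, 110 °C
Reagents that add atoms: none
Why: Et3N removes the benzylic proton of 14, which is acidified by the phosphonium group, the aryl ring and the acetal, to give ylide 15. The ylide carbon adds to the carbonyl carbon of the neighbouring aryl ester in a 5-exo-trig closure, and the oxaphosphetane so formed expels Ph3P=O to leave the C2=C3 bond and the aromatic furan ring. The closest known reaction is the intramolecular ester Wittig olefination of o-acyloxybenzyl phosphonium salts to 2-aryl- and 2,3-disubstituted benzofurans; the acetal on the ylide carbon is the new element of the substrate. No stereocentre is formed, and the one in 14 becomes the sp2 carbon C3. The step needs olefination to win over C-acylation and over β-loss of methoxide: the ylide carbon is fully substituted, so an acylated product could not form a new ylide, and dialkoxyethyl ylides are established olefination reagents whose alkoxide groups leave poorly. A non-nucleophilic amine leaves the ester, the methoxymethyl ethers and the acetal untouched, and the gain of aromaticity pulls the closure forward.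

Step 10
Reactants: 16 2-[2,4-bis(methoxymethoxy)phenyl]-3-(dimethoxymethyl)-4,6-dimethoxy-5-(3-methylbut-2-en-1-yl)benzofuran
Product: 17 2-(2,4-dihydroxyphenyl)-4,6-dimethoxy-5-(3-methylbut-2-en-1-yl)benzofuran-3-carbaldehyde
Conditions: 3 M aq. HCl, THF, 50 °C
Reagents that add atoms: water, O
Why: Acid hydrolysis of the dimethyl acetal and of both methoxymethyl ethers in one operation; both oxygens next to the prenyl group are still methyl ethers, so no chroman can close, and the alcohol-free medium prevents a cyclic mixed acetal between the 2'-hydroxyl and the aldehyde.

Step 11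
Reactants: 17 2-(2,4-dihydroxyphenyl)-4,6-dimethoxy-5-(3-methylbut-2-en-1-yl)benzofuran-3-carbaldehyde
Product: 18 2-(2,4-dihydroxyphenyl)-4-hydroxy-6-methoxy-5-(3-methylbut-2-en-1-yl)benzofuran-3-carbaldehyde
Conditions: MgI2·OEt2 (3 equiv), toluene, 80 °C; aq. NaH2PO4
Reagents that add atoms: none
Why: Chelation-assisted O-demethylation, in which magnesium bridges the formyl oxygen and the peri 4-methoxy oxygen and iodide removes the methyl group by SN2; the 6-methoxy group has no carbonyl partner, and the 4-methoxy group, flanked on both sides, is twisted out of conjugation and more Lewis basic. The neutral, aprotic medium should spare the prenyl group beside the new phenol.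

## Compound list

1 | 3,5-dimethoxyphenol | COc1cc(O)cc(OC)c1 | starting material
2 | (3,5-dimethoxyphenoxy)triisopropylsilane | COc1cc(O[Si](C(C)C)(C(C)C)C(C)C)cc(OC)c1 | intermediate
3 | prenyl bromide (1-bromo-3-methylbut-2-ene) | CC(C)=CCBr | starting material
4 | [2,6-dimethoxy-4-(triisopropylsilyloxy)phenyl]lithium | [Li]c1c(OC)cc(O[Si](C(C)C)(C(C)C)C(C)C)cc1OC | intermediate (not isolated)
5 | triisopropyl[3,5-dimethoxy-4-(3-methylbut-2-en-1-yl)phenoxy]silane | COc1cc(O[Si](C(C)C)(C(C)C)C(C)C)cc(OC)c1CC=C(C)C | intermediate
6 | 3,5-dimethoxy-4-(3-methylbut-2-en-1-yl)phenol | COc1cc(O)cc(OC)c1CC=C(C)C | intermediate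
7 | 2,2-dimethoxyacetaldehyde | COC(OC)C=O | starting material
8 | bromomagnesium 3,5-dimethoxy-4-(3-methylbut-2-en-1-yl)phenoxide | COc1cc(O[Mg]Br)cc(OC)c1CC=C(C)C | intermediate (not isolated)
9 | racemic 2-(1-hydroxy-2,2-dimethoxyethyl)-3,5-dimethoxy-4-(3-methylbut-2-en-1-yl)phenol | COC(OC)C(O)c1c(O)cc(OC)c(CC=C(C)C)c1OC | intermediate
10 | racemic {1-[2-hydroxy-4,6-dimethoxy-5-(3-methylbut-2-en-1-yl)phenyl]-2,2-dimethoxyethyl}triphenylphosphonium bromide | COC(OC)C(c1c(O)cc(OC)c(CC=C(C)C)c1OC)[P+](c1ccccc1)(c1ccccc1)c1ccccc1.[Br-] | intermediate
11 | 2,4-dihydroxybenzoic acid | OC(=O)c1ccc(O)cc1O | starting material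
12 | methoxymethyl 2,4-bis(methoxymethoxy)benzoate | COCOC(=O)c1ccc(OCOC)cc1OCOC | intermediate
13 | 2,4-bis(methoxymethoxy)benzoic acid | OC(=O)c1ccc(OCOC)cc1OCOC | intermediate
14 | racemic {1-[2-{[2,4-bis(methoxymethoxy)benzoyl]oxy}-4,6-dimethoxy-5-(3-methylbut-2-en-1-yl)phenyl]-2,2-dimethoxyethyl}triphenylphosphonium bromide | COC(OC)C(c1c(OC(=O)c2ccc(OCOC)cc2OCOC)cc(OC)c(CC=C(C)C)c1OC)[P+](c1ccccc1)(c1ccccc1)c1ccccc1.[Br-] | intermediate
15 | 2-[2,2-dimethoxy-1-(triphenylphosphoranylidene)ethyl]-3,5-dimethoxy-4-(3-methylbut-2-en-1-yl)phenyl 2,4-bis(methoxymethoxy)benzoate (ylide) | COC(OC)C(c1c(OC(=O)c2ccc(OCOC)cc2OCOC)cc(OC)c(CC=C(C)C)c1OC)=P(c1ccccc1)(c1ccccc1)c1ccccc1 | intermediate (not isolated)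
16 | 2-[2,4-bis(methoxymethoxy)phenyl]-3-(dimethoxymethyl)-4,6-dimethoxy-5-(3-methylbut-2-en-1-yl)benzofuran | COC(OC)c1c(-c2ccc(OCOC)cc2OCOC)oc2cc(OC)c(CC=C(C)C)c(OC)c12 | intermediate
17 | 2-(2,4-dihydroxyphenyl)-4,6-dimethoxy-5-(3-methylbut-2-en-1-yl)benzofuran-3-carbaldehyde | COc1cc2oc(-c3ccc(O)cc3O)c(C=O)c2c(OC)c1CC=C(C)C | intermediate
18 | 2-(2,4-dihydroxyphenyl)-4-hydroxy-6-methoxy-5-(3-methylbut-2-en-1-yl)benzofuran-3-carbaldehyde | COc1cc2oc(-c3ccc(O)cc3O)c(C=O)c2c(O)c1CC=C(C)C | target

## Step count and risks

Total: 11 steps. Longest linear sequence: 9 steps (steps 1 to 5 and 8 to 11, from 1); the ring B branch (steps 6 and 7) joins at step 8.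

Least certain steps:

Step 9 (key step). The most likely failure is a stalled or diverted ylide. The ylide carbon lies between a triphenylphosphonium group, an acetal carbon and an aryl ring with two ortho substituents, so deprotonation and the approach to the ester carbonyl are both hindered. Loss of methoxide from the ylide, or dissociation of the phosphine from the very electron-rich benzylic position, could then overtake olefination. The fallback forms the same C2=C3 bond by reductive carbonyl coupling and sets out from 9. Activated MnO2 in CH2Cl2 should oxidise the benzylic alcohol to 1-[2-hydroxy-4,6-dimethoxy-5-(3-methylbut-2-en-1-yl)phenyl]-2,2-dimethoxyethanone F1. Esterification of the phenol of F1 with 13 (DCC, DMAP) should give 2-(2,2-dimethoxyacetyl)-3,5-dimethoxy-4-(3-methylbut-2-en-1-yl)phenyl 2,4-bis(methoxymethoxy)benzoate F2. A McMurry-type keto–ester coupling of F2 with low-valent titanium (TiCl3, Zn, DME, reflux) should close the furan and return to the route at 16.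

Step 5. The acid needed to ionise the benzylic alcohol may also ionise the dimethyl acetal. That would lead to loss of methanol, closure of the phenol onto the oxocarbenium ion, or a hydride shift toward the acetal carbon. HBr could also add to the prenyl alkene if warming is needed. The fallback generates the quinone methide without acid and sets out from 9. Silylation of the phenol (TBSCl, imidazole) should give racemic 1-[2-(tert-butyldimethylsilyloxy)-4,6-dimethoxy-5-(3-methylbut-2-en-1-yl)phenyl]-2,2-dimethoxyethanol F3. Acetylation of the benzylic hydroxyl of F3 (Ac2O, pyridine, DMAP) should give racemic 1-[2-(tert-butyldimethylsilyloxy)-4,6-dimethoxy-5-(3-methylbut-2-en-1-yl)phenyl]-2,2-dimethoxyethyl acetate F4. CsF with PPh3 in MeCN should unmask the phenoxide of F4, which expels acetate by 1,4-elimination; the phosphine adds to the quinone methide, and pyridinium bromide protonates the betaine. The sequence comes back at 10.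

Step 4. The magnesium phenoxide may be quenched by residual water from the aldehyde source, or the aldehyde may oligomerise, so that conversion stays low. On prolonged reaction the product could ionise and alkylate a second molecule of phenol. The fallback uses a boron template that tolerates the aqueous aldehyde and sets out from 6. Heating 6 with commercial aqueous 7, PhB(OH)2 and catalytic propionic acid in toluene with azeotropic removal of water should give racemic 4-(dimethoxymethyl)-5,7-dimethoxy-6-(3-methylbut-2-en-1-yl)-2-phenyl-4H-1,3,2-benzodioxaborinine F5. Transesterification of F5 with diethanolamine in THF releases the diol and comes back at 9.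

Step 11. Magnesium may be held by the ring B phenols, or the seven-membered chelate may be too weak, so that demethylation is slow; forcing it could cost the 6-methoxy group or the prenyl group. The fallback masks ring B and uses a boron Lewis acid; it sets out from 17. Ac2O and pyridine should give 4-[3-formyl-4,6-dimethoxy-5-(3-methylbut-2-en-1-yl)benzofuran-2-yl]-1,3-phenylene diacetate F6. BCl3 in CH2Cl2 at −78 °C, quenched cold into aqueous NaHCO3, should cleave the chelated and hindered 4-methyl ether of F6 to 4-[3-formyl-4-hydroxy-6-methoxy-5-(3-methylbut-2-en-1-yl)benzofuran-2-yl]-1,3-phenylene diacetate F7. K2CO3 in MeOH at 0 °C removes the acetates of F7 and reaches 18.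

## Further compounds

F1 | step 9 | 1-[2-hydroxy-4,6-dimethoxy-5-(3-methylbut-2-en-1-yl)phenyl]-2,2-dimethoxyethanone | COC(OC)C(=O)c1c(O)cc(OC)c(CC=C(C)C)c1OC
F2 | step 9 | 2-(2,2-dimethoxyacetyl)-3,5-dimethoxy-4-(3-methylbut-2-en-1-yl)phenyl 2,4-bis(methoxymethoxy)benzoate | COC(OC)C(=O)c1c(OC(=O)c2ccc(OCOC)cc2OCOC)cc(OC)c(CC=C(C)C)c1OC
F3 | step 5 | racemic 1-[2-(tert-butyldimethylsilyloxy)-4,6-dimethoxy-5-(3-methylbut-2-en-1-yl)phenyl]-2,2-dimethoxyethanol | COC(OC)C(O)c1c(O[Si](C)(C)C(C)(C)C)cc(OC)c(CC=C(C)C)c1OC
F4 | step 5 | racemic 1-[2-(tert-butyldimethylsilyloxy)-4,6-dimethoxy-5-(3-methylbut-2-en-1-yl)phenyl]-2,2-dimethoxyethyl acetate | COC(OC)C(OC(C)=O)c1c(O[Si](C)(C)C(C)(C)C)cc(OC)c(CC=C(C)C)c1OC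
F5 | step 4 | racemic 4-(dimethoxymethyl)-5,7-dimethoxy-6-(3-methylbut-2-en-1-yl)-2-phenyl-4H-1,3,2-benzodioxaborinine | COC(OC)C1OB(c2ccccc2)Oc2cc(OC)c(CC=C(C)C)c(OC)c21
F6 | step 11 | 4-[3-formyl-4,6-dimethoxy-5-(3-methylbut-2-en-1-yl)benzofuran-2-yl]-1,3-phenylene diacetate | COc1cc2oc(-c3ccc(OC(C)=O)cc3OC(C)=O)c(C=O)c2c(OC)c1CC=C(C)C
F7 | step 11 | 4-[3-formyl-4-hydroxy-6-methoxy-5-(3-methylbut-2-en-1-yl)benzofuran-2-yl]-1,3-phenylene diacetate | COc1cc2oc(-c3ccc(OC(C)=O)cc3OC(C)=O)c(C=O)c2c(O)c1CC=C(C)C
A1 | alternative 1 | 7,9-dimethoxy-8-(3-methylbut-2-en-1-yl)-6H-benzofuro[3,2-c]chromen-3-yl pivalate | COc1cc2oc3-c4ccc(OC(=O)C(C)(C)C)cc4OCc3c2c(OC)c1CC=C(C)C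
A2 | alternative 1 | 4-[4,6-dimethoxy-5-(3-methylbut-2-en-1-yl)benzofuran-2-yl]-3-hydroxyphenyl pivalate | COc1cc2oc(-c3ccc(OC(=O)C(C)(C)C)cc3O)cc2c(OC)c1CC=C(C)C
A3 | alternative 2 | 2-[2,4-bis(methoxymethoxy)phenyl]-3-(1,3-dioxolan-2-yl)-6-methoxy-5-(3-methylbut-2-en-1-yl)benzofuran-4-ol | COc1cc2oc(-c3ccc(OCOC)cc3OCOC)c(C3OCCO3)c2c(O)c1CC=C(C)C
A4 | alternative 2 | 2-diazo-1-{5-[2,4-bis(methoxymethoxy)phenyl]-4-(1,3-dioxolan-2-yl)furan-2-yl}ethanone | [N-]=[N+]=CC(=O)c1cc(C2OCCO2)c(-c2ccc(OCOC)cc2OCOC)o1
A5 | alternative 2 | 1-methoxy-5-methylhex-4-en-1-yne | COC#CCC=C(C)C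
A6 | alternative 3 | 2-(2,4-dihydroxyphenyl)-4,6-dimethoxy-5-(3-methylbut-2-en-1-yl)benzofuran-3-carbaldehyde | COc1cc2oc(-c3ccc(O)cc3O)c(C=O)c2c(OC)c1CC=C(C)C
A7 | alternative 3 | 7-hydroxy-3-[2-hydroxy-4,6-dimethoxy-5-(3-methylbut-2-en-1-yl)phenyl]chromen-4-one | O=c1c(-c2c(O)cc(OC)c(CC=C(C)C)c2OC)coc2cc(O)ccc12
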